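**Plan**
- Retrosynthesis: the two ring A benzyl ethers and the two ring B acetates are removed from the flavone, then O1–C8a of ring C is cut to give an open 1,3-diketone, and C2–C3 of that diketone is cut to give a ring A methyl ketone and a ring B aroyl chloride.
- Forward: the ring A ketone comes from acetosyringone (the C5 oxygen enters by ring bromination and copper-catalysed hydroxylation). The ring B acid comes from 2-hydroxy-4-methoxybenzoic acid (the C5' oxygen enters by Elbs oxidation). C2–C3 is joined by soft-enolisation acylation, ring C is closed last, and the protecting groups are then removed.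
- Enabling feature: in the diketone, C8a is the only hydrogen-bearing carbon of the tetraoxygenated ring A, ortho to the C8 methoxy and para to the C6 methoxy group. The oxygen on C2 (the future O1) reaches it through a six-membered transition state, so anodic oxidation of ring A can form O1–C8a.
- Ring B is carried as its 2',5'-diacetate. With benzyl ethers its para-dialkoxy pattern would probably be oxidised before the contiguous tetraalkoxy ring A; the ester oxygens make it much harder to oxidise and keep the 2'-oxygen from closing the isomeric chromone.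
- Stereochemistry: the target is achiral and no stereocentre is created.

Key step: step 9

Assumption: acetosyringone and 2-hydroxy-4-methoxybenzoic acid are bought. Flavone locants (O1, C2 … C8a, primed for ring B) are used for the corresponding atoms of the open-chain precursors as well.

**Route**

Step 1
Reactants: 1 acetosyringone, 1-(4-hydroxy-3,5-dimethoxyphenyl)ethan-1-one
Product: 2 1-[4-(benzyloxy)-3,5-dimethoxyphenyl]ethan-1-one
Conditions: BnBr, K2CO3, DMF, 60 °C
Reagents that add atoms: benzyl bromide, BrCc1ccccc1
Why: Williamson etherification of the only phenol, which lies para to the acetyl group and is readily deprotonated by K2CO3, should proceed cleanly with benzyl bromide.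

Step 2
Reactants: 2 1-[4-(benzyloxy)-3,5-dimethoxyphenyl]ethan-1-one
Product: 3 1-[4-(benzyloxy)-2-bromo-3,5-dimethoxyphenyl]ethan-1-one
Conditions: NBS (1.05 equiv), MeCN, 0 °C to rt, dark
Reagents that add atoms: N-bromosuccinimide, O=C1CCC(=O)N1Br
Why: Electrophilic aromatic bromination in a polar aprotic solvent should occur at one of the two equivalent ring C–H positions, each ortho to one methoxy group and para to the other, faster than at the acetyl methyl group, whose bromination needs acid-catalysed enolisation.

Step 3
Reactants: 3 1-[4-(benzyloxy)-2-bromo-3,5-dimethoxyphenyl]ethan-1-one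
Product: 4 1-[4-(benzyloxy)-2-hydroxy-3,5-dimethoxyphenyl]ethan-1-one
Conditions: CuI (10 mol %), 1,10-phenanthroline (20 mol %), KOH, DMSO/H2O 1:1, 100 °C; then aq. HCl
Reagents that add atoms: potassium hydroxide, [K+].[OH-]
Why: Ullmann-type copper-catalysed hydroxylation of the aryl bromide should be assisted by the ortho acetyl group, which chelates copper and stabilises the phenoxide formed, while the ethers are inert to hydroxide.

Step 4
Reactants: 4 1-[4-(benzyloxy)-2-hydroxy-3,5-dimethoxyphenyl]ethan-1-one
Product: 5 1-[2,4-bis(benzyloxy)-3,5-dimethoxyphenyl]ethan-1-one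
Conditions: BnBr, K2CO3, Bu4NI (cat.), DMF, 70 °C
Reagents that add atoms: benzyl bromide, BrCc1ccccc1
Why: Williamson etherification of the hydrogen-bonded ortho phenol needs warming but has no competing nucleophile, since the methyl ketone is not alkylated under carbonate base.

Step 5
Reactants: 6 2-hydroxy-4-methoxybenzoic acid
Product: 8 2,5-dihydroxy-4-methoxybenzoic acid, via 5-sulfooxy acid 7 (not isolated)
Conditions: K2S2O8, aq. NaOH, 0 °C to rt; then 2 M HCl, 70 °C
Reagents that add atoms: potassium peroxodisulfate, [K+].[K+].[O-]S(=O)(=O)OOS(=O)(=O)[O-]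
Why: Elbs persulfate oxidation attacks the phenolate para to its oxygen, here the free C5 next to the methoxy group, and mild acid hydrolysis of the aryl sulfate releases the hydroquinone, as in the conversion of salicylic acid into gentisic acid.

Step 6
Reactants: 8 2,5-dihydroxy-4-methoxybenzoic acid
Product: 9 2,5-diacetoxy-4-methoxybenzoic acid
Conditions: Ac2O, H2SO4 (cat.), 60 °C; then H2O
Reagents that add atoms: acetic anhydride, CC(=O)OC(C)=O
Why: Acid-catalysed O-acetylation of both phenols follows the aspirin preparation, and the aqueous quench hydrolyses any mixed anhydride back to the free carboxylic acid.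

Step 7
Reactants: 9 2,5-diacetoxy-4-methoxybenzoic acid
Product: 10 2,5-diacetoxy-4-methoxybenzoyl chloride
Conditions: (COCl)2, DMF (cat.), CH2Cl2, 0 °C to rt; evaporate, use crude
Reagents that add atoms: oxalyl chloride, O=C(Cl)C(=O)Cl
Why: Activation of the acid by the chloroiminium species from DMF and oxalyl chloride gives the aroyl chloride under neutral conditions that leave aryl acetates intact, as in the preparation of O-acetylsalicyloyl chloride.

Step 8
Reactants: 5 1-[2,4-bis(benzyloxy)-3,5-dimethoxyphenyl]ethan-1-one; 10 2,5-diacetoxy-4-methoxybenzoyl chloride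
Product: 11 2-{3-[2,4-bis(benzyloxy)-3,5-dimethoxyphenyl]-3-oxopropanoyl}-5-methoxy-1,4-phenylene diacetate
Conditions: MgBr2·OEt2, i-Pr2NEt, CH2Cl2, rt; then 1 M HCl
Reagents that add atoms: none
Why: Soft enolisation of the methyl ketone as its magnesium enolate with an amine base gives C-acylation by the aroyl chloride in a crossed-Claisen-type reaction that forms C2–C3, under conditions too mild to cleave or transfer the aryl acetates, and the chelated magnesium diketonate resists a second acylation.

Step 9
Reactants: 11 2-{3-[2,4-bis(benzyloxy)-3,5-dimethoxyphenyl]-3-oxopropanoyl}-5-methoxy-1,4-phenylene diacetate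
Product: 12 2-[5,7-bis(benzyloxy)-6,8-dimethoxy-4-oxo-4H-chromen-2-yl]-5-methoxy-1,4-phenylene diacetate
Conditions: undivided cell, graphite anode, platinum cathode, Bu4NPF6 (0.1 M), HFIP/CH2Cl2 9:1, constant current 2 mA cm-2, 2.2 F mol-1, rt
Reagents that add atoms: none
Why: Proposed new method: the anode takes one electron from ring A, by design the only electron-rich arene of 11 (four ether oxygens, against one ether and two ester oxygens on ring B), and the radical cation is attacked at C8a, its single C–H carbon lying ortho to the C8 methoxy and para to the C6 methoxy group, by the oxygen on C2 of the enolised diketone; loss of a second electron and of a proton rearomatises ring A, while the cathode reduces protons of HFIP to H2. The closest known reaction types are the anodic dehydrogenative C–O cyclisations of biaryl-2-carboxylic acids to benzocoumarins and of anilides to benzoxazoles, and anodic C–H functionalisation of alkoxyarenes through their radical cations in HFIP; closure of a diketone enol oxygen onto an arene C–H bond to give a chromone has not been shown. Ring C closes as a six-membered ring by attack of O1 on the aromatic carbon C8a (formally 6-endo with respect to the C4a–C8a bond), which requires the enol to turn out of its internal hydrogen bond, and the hydrogen-bond-donating solvent should help with that. No stereocentre is formed. The step needs oxidation of ring A and not of ring B or of the enol, which the acetate groups on ring B and the absence of base are meant to secure, and it needs bond formation at C8a and not at an oxygen-bearing ring carbon, which follows because only attack at the C–H carbon can end in rearomatisation by proton loss in a solvent that offers no second nucleophile. Chromone 12 is a vinylogous ester and should be harder to oxidise than 11, and the charge is held a little above two faradays per mole to protect it.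

Step 10
Reactants: 12 2-[5,7-bis(benzyloxy)-6,8-dimethoxy-4-oxo-4H-chromen-2-yl]-5-methoxy-1,4-phenylene diacetate
Product: 13 2-(5,7-dihydroxy-6,8-dimethoxy-4-oxo-4H-chromen-2-yl)-5-methoxy-1,4-phenylene diacetate
Conditions: H2 (1 atm), palladium on carbon (Pd/C, 10%), EtOAc/THF, rt
Reagents that add atoms: none
Why: Hydrogenolysis of aryl benzyl ethers over palladium on carbon is standard for benzyloxyflavones and should leave the aryl acetates, the methyl ethers and the chromone double bond untouched at one atmosphere and room temperature.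

Step 11
Reactants: 13 2-(5,7-dihydroxy-6,8-dimethoxy-4-oxo-4H-chromen-2-yl)-5-methoxy-1,4-phenylene diacetate
Product: 14 2-(2,5-dihydroxy-4-methoxyphenyl)-5,7-dihydroxy-6,8-dimethoxy-4H-chromen-4-one
Conditions: HCl (1.25 M in MeOH), 40 °C, argon
Reagents that add atoms: none
Why: Acid-catalysed transesterification with methanol should cleave both aryl acetates, while the acidic oxygen-free medium protects the hydroquinone unit of ring B from oxidation and avoids base-induced opening of ring C.

**Compound list**

1 | acetosyringone, 1-(4-hydroxy-3,5-dimethoxyphenyl)ethan-1-one | CC(=O)c1cc(OC)c(O)c(OC)c1 | starting material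
2 | 1-[4-(benzyloxy)-3,5-dimethoxyphenyl]ethan-1-one | CC(=O)c1cc(OC)c(OCc2ccccc2)c(OC)c1 | intermediate
3 | 1-[4-(benzyloxy)-2-bromo-3,5-dimethoxyphenyl]ethan-1-one | CC(=O)c1cc(OC)c(OCc2ccccc2)c(OC)c1Br | intermediate
4 | 1-[4-(benzyloxy)-2-hydroxy-3,5-dimethoxyphenyl]ethan-1-one | CC(=O)c1cc(OC)c(OCc2ccccc2)c(OC)c1O | intermediate
5 | 1-[2,4-bis(benzyloxy)-3,5-dimethoxyphenyl]ethan-1-one | CC(=O)c1cc(OC)c(OCc2ccccc2)c(OC)c1OCc1ccccc1 | intermediate
6 | 2-hydroxy-4-methoxybenzoic acid | COc1ccc(C(=O)O)c(O)c1 | starting material
7 | 2-hydroxy-4-methoxy-5-(sulfooxy)benzoic acid (present as its salt) | COc1cc(O)c(C(=O)O)cc1OS(=O)(=O)O | intermediate (not isolated)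
8 | 2,5-dihydroxy-4-methoxybenzoic acid | COc1cc(O)c(C(=O)O)cc1O | intermediate
9 | 2,5-diacetoxy-4-methoxybenzoic acid | COc1cc(OC(C)=O)c(C(=O)O)cc1OC(C)=O | intermediate
10 | 2,5-diacetoxy-4-methoxybenzoyl chloride | COc1cc(OC(C)=O)c(C(Cl)=O)cc1OC(C)=O | intermediate
11 | 2-{3-[2,4-bis(benzyloxy)-3,5-dimethoxyphenyl]-3-oxopropanoyl}-5-methoxy-1,4-phenylene diacetate | COc1cc(C(=O)CC(=O)c2cc(OC(C)=O)c(OC)cc2OC(C)=O)c(OCc2ccccc2)c(OC)c1OCc1ccccc1 | intermediate
12 | 2-[5,7-bis(benzyloxy)-6,8-dimethoxy-4-oxo-4H-chromen-2-yl]-5-methoxy-1,4-phenylene diacetate | COc1cc(OC(C)=O)c(-c2cc(=O)c3c(OCc4ccccc4)c(OC)c(OCc4ccccc4)c(OC)c3o2)cc1OC(C)=O | intermediate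
13 | 2-(5,7-dihydroxy-6,8-dimethoxy-4-oxo-4H-chromen-2-yl)-5-methoxy-1,4-phenylene diacetate | COc1cc(OC(C)=O)c(-c2cc(=O)c3c(O)c(OC)c(O)c(OC)c3o2)cc1OC(C)=O | intermediate
14 | 2-(2,5-dihydroxy-4-methoxyphenyl)-5,7-dihydroxy-6,8-dimethoxy-4H-chromen-4-one | COc1cc(O)c(-c2cc(=O)c3c(O)c(OC)c(O)c(OC)c3o2)cc1O | target

**Step count and risks**

Total steps: 11. Longest linear sequence: 8 steps (1, 2, 3, 4, 8, 9, 10, 11 from acetosyringone); the ring B branch (5, 6, 7) joins at step 8.

Steps most likely to fail:

1. Step 9 (proposed new method). The anode may oxidise the enol or ring B instead of ring A, the chromone may be over-oxidised, or a benzyl group may be lost from the ring A radical cation, so that O1–C8a does not form cleanly. The fallback makes the same bond by a known Ullmann-type O-arylation and sets out from 5 and 8. NBS in MeCN should brominate 5 at its only free ring position to give 1-[2,4-bis(benzyloxy)-6-bromo-3,5-dimethoxyphenyl]ethan-1-one F1. Acid 8 is perbenzylated (BnBr, K2CO3, DMF) to benzyl 2,5-bis(benzyloxy)-4-methoxybenzoate F2; acetates are no longer needed because no anodic step follows. Claisen condensation of the sodium enolate of F1 with F2 (NaH, THF, reflux) should give 1-[2,4-bis(benzyloxy)-6-bromo-3,5-dimethoxyphenyl]-3-[2,5-bis(benzyloxy)-4-methoxyphenyl]propane-1,3-dione F3. CuI, 1,10-phenanthroline and K2CO3 in DMF at 100 °C should then close ring C by intramolecular O-arylation to 5,7-bis(benzyloxy)-2-[2,5-bis(benzyloxy)-4-methoxyphenyl]-6,8-dimethoxy-4H-chromen-4-one F4. Hydrogenolysis over palladium on carbon removes all four benzyl groups, and the fallback rejoins the route at 14.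

2. Step 3. Under hot hydroxide the methyl ketone may undergo aldol self-condensation, or the doubly ortho-substituted bromide may be reduced instead of substituted. The fallback replaces substitution by borylation and oxidation and sets out from 3. Miyaura borylation (B2pin2, PdCl2(dppf), KOAc, dioxane, 90 °C) should give 1-[4-(benzyloxy)-3,5-dimethoxy-2-(4,4,5,5-tetramethyl-1,3,2-dioxaborolan-2-yl)phenyl]ethan-1-one F5. Oxidation of the C–B bond with NaBO3·4H2O in THF/H2O at rt gives the phenol, and the fallback rejoins the route at 4.

3. Step 8. The magnesium enolate may be O-acylated, an acetyl group may migrate from a ring B phenol ester to the diketonate, or MgBr2 may cleave the ortho benzyl ether. The fallback builds C2–C3 by an aldol addition at the alcohol oxidation level and sets out from 10 and 5. Rosenmund reduction of 10 (H2, Pd/BaSO4, 2,6-lutidine, THF) should give 2-formyl-5-methoxy-1,4-phenylene diacetate F6. Ketone 5 is converted with TMSOTf and Et3N in CH2Cl2 into {1-[2,4-bis(benzyloxy)-3,5-dimethoxyphenyl]ethenoxy}trimethylsilane F7. A Mukaiyama aldol addition of F7 to F6 (BF3·OEt2, CH2Cl2, −78 °C) should give racemic 2-{3-[2,4-bis(benzyloxy)-3,5-dimethoxyphenyl]-1-hydroxy-3-oxopropyl}-5-methoxy-1,4-phenylene diacetate F8, whose single stereocentre is removed in the next operation. Oxidation of the β-hydroxy ketone with IBX in EtOAc at 75 °C gives the diketone, and the fallback rejoins the route at 11.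

**Further compounds**

F1 | step 9 | 1-[2,4-bis(benzyloxy)-6-bromo-3,5-dimethoxyphenyl]ethan-1-one | CC(=O)c1c(Br)c(OC)c(OCc2ccccc2)c(OC)c1OCc1ccccc1
F2 | step 9 | benzyl 2,5-bis(benzyloxy)-4-methoxybenzoate | COc1cc(OCc2ccccc2)c(C(=O)OCc2ccccc2)cc1OCc1ccccc1
F3 | step 9 | 1-[2,4-bis(benzyloxy)-6-bromo-3,5-dimethoxyphenyl]-3-[2,5-bis(benzyloxy)-4-methoxyphenyl]propane-1,3-dione | COc1cc(OCc2ccccc2)c(C(=O)CC(=O)c2c(Br)c(OC)c(OCc3ccccc3)c(OC)c2OCc2ccccc2)cc1OCc1ccccc1
F4 | step 9 | 5,7-bis(benzyloxy)-2-[2,5-bis(benzyloxy)-4-methoxyphenyl]-6,8-dimethoxy-4H-chromen-4-one | COc1cc(OCc2ccccc2)c(-c2cc(=O)c3c(OCc4ccccc4)c(OC)c(OCc4ccccc4)c(OC)c3o2)cc1OCc1ccccc1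
F5 | step 3 | 1-[4-(benzyloxy)-3,5-dimethoxy-2-(4,4,5,5-tetramethyl-1,3,2-dioxaborolan-2-yl)phenyl]ethan-1-one | CC(=O)c1cc(OC)c(OCc2ccccc2)c(OC)c1B1OC(C)(C)C(C)(C)O1
F6 | step 8 | 2-formyl-5-methoxy-1,4-phenylene diacetate | COc1cc(OC(C)=O)c(C=O)cc1OC(C)=O
F7 | step 8 | {1-[2,4-bis(benzyloxy)-3,5-dimethoxyphenyl]ethenoxy}trimethylsilane | C=C(O[Si](C)(C)C)c1cc(OC)c(OCc2ccccc2)c(OC)c1OCc1ccccc1
F8 | step 8 | 2-{3-[2,4-bis(benzyloxy)-3,5-dimethoxyphenyl]-1-hydroxy-3-oxopropyl}-5-methoxy-1,4-phenylene diacetate (racemic) | COc1cc(C(=O)CC(O)c2cc(OC(C)=O)c(OC)cc2OC(C)=O)c(OCc2ccccc2)c(OC)c1OCc1ccccc1
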